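Rings A and B of the drimane core share the C5–C10 bond, and ring B is functionalised only at C8 and C9; the trans-decalin is therefore taken as the product of a type 1 intramolecular Diels–Alder reaction. An acyclic (3R)-trienal, in which a 2-(trimethylsilylmethyl)diene (C7=C8–C9=C10) and an (E)-enal (C5=C6) are joined by the C1–C4 chain, closes both rings under chiral iminium catalysis, forming C5–C10 and C6–C7 and setting C5 and the quaternary C10. The formyl group is then excised, the allylsilane is unmasked to the C8 exocyclic alkene (setting C9) and hydrated, and the umbelliferyl ether and angelate are added last.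

Key step: step 7

Remark: bicyclic compounds carry drimane numbering (ring A: C1–C5 and C10; ring B: C5–C10; C11 = CH2O on C9; C12 = the carbon on C8; C15 = the methyl on C10), α is the face opposite the C10 methyl, and the same numbers are used for the corresponding carbons of the acyclic precursors.

Step 1
Reactants: 1 pent-4-ynal; 2 3-methylbuta-1,2-diene
Product: 5 (4R)-3,3-dimethyloct-1-en-7-yn-4-ol, via prenyldiisopinocampheylborane 3 (not isolated), via homoallyl borinate 4 (not isolated)
Conditions: (−)-Ipc2BH [from (+)-α-pinene], 2, THF, −25 °C; then 1, −78 °C; NaOH, H2O2, 0 °C → rt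
Reagents that add atoms: none
Why: Brown asymmetric allylboration (reverse prenylation): the prenylborane formed by hydroboration of the allene at its CH2 terminus adds through its γ-carbon in a closed chair (Zimmerman–Traxler) transition state to the si face of the aldehyde selected by the isopinocampheyl groups, which should give the (R)-carbinol (C3) flanked by the gem-dimethyl carbon and the vinyl group.

Step 2
Reactants: 5 (4R)-3,3-dimethyloct-1-en-7-yn-4-ol
Product: 6 triethyl{[(4R)-3,3-dimethyloct-1-en-7-yn-4-yl]oxy}silane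
Conditions: TESOTf, 2,6-lutidine, CH2Cl2, −78 → 0 °C
Reagents that add atoms: triethylsilyl trifluoromethanesulfonate, CC[Si](CC)(CC)OS(=O)(=O)C(F)(F)F
Why: Silyl ether formation with a silyl triflate, reactive enough for the neopentyl-type carbinol, masks the alkoxide that could misdirect step 4 with a group that the acid of step 9 removes; no stereocenter is touched.

Step 3
Reactants: 6 triethyl{[(4R)-3,3-dimethyloct-1-en-7-yn-4-yl]oxy}silane
Product: 8 (6R)-7,7-dimethyl-6-(triethylsilyloxy)non-8-en-2-yn-1-ol, via lithium acetylide 7 (not isolated)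
Conditions: n-BuLi, THF, −78 °C; (CH2O)n, −78 °C → rt; H2O
Reagents that add atoms: formaldehyde (as paraformaldehyde), C=O
Why: Deprotonation of the terminal alkyne and 1,2-addition of the acetylide to formaldehyde (alkynylation) give the propargylic alcohol that carries C11; no stereocenter is formed.

Step 4
Reactants: 8 (6R)-7,7-dimethyl-6-(triethylsilyloxy)non-8-en-2-yn-1-ol
Product: 10 (2E,6R)-2-iodo-3,7,7-trimethyl-6-(triethylsilyloxy)nona-2,8-dien-1-ol, via alkenylmagnesium bromide 9 (not isolated)
Conditions: MeMgBr (5 equiv), Fe(acac)3 (20 mol%), THF, −78 → 0 °C; I2, −78 → 0 °C; H2O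
Reagents that add atoms: methylmagnesium bromide, C[Mg]Br; iodine, [I][I]
Why: Alkoxide-directed iron-catalysed syn-carbomagnesiation of a propargylic alcohol places methyl on the distal alkyne carbon (C10) and magnesium on the proximal one (C9), cis to each other, and iodinolysis with retention should give the single tetrasubstituted (E)-iodoalkene in which the tether carbon C1 is cis to CH2OH.

Step 5
Reactants: 10 (2E,6R)-2-iodo-3,7,7-trimethyl-6-(triethylsilyloxy)nona-2,8-dien-1-ol; 11 (E)-but-2-enal
Product: 12 (2E,5R,8E)-10-hydroxy-9-iodo-4,4,8-trimethyl-5-(triethylsilyloxy)deca-2,8-dienal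
Conditions: 11 (5 equiv), second-generation Hoveyda–Grubbs catalyst (5 mol%), CH2Cl2, 40 °C
Reagents that add atoms: none
Why: Olefin cross-metathesis with an excess of the enal partner: only the monosubstituted vinyl group can enter the catalytic cycle (the tetrasubstituted iodoalkene is inert), and the conjugated (E)-enal is the thermodynamic product; no stereocenter is affected.

Step 6
Reactants: 12 (2E,5R,8E)-10-hydroxy-9-iodo-4,4,8-trimethyl-5-(triethylsilyloxy)deca-2,8-dienal; 13 (2-bromoprop-2-en-1-yl)trimethylsilane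
Product: 16 (2E,5R,8Z)-9-(hydroxymethyl)-4,4,8-trimethyl-10-methylidene-5-(triethylsilyloxy)-11-(trimethylsilyl)undeca-2,8-dienal, via allylsilane Grignard reagent 14 (not isolated), via alkenylzinc chloride 15 (not isolated)
Conditions: 13, Mg, THF, rt; ZnCl2, 0 °C; then 12, Pd2(dba)3 (2.5 mol%), SPhos (10 mol%), THF, 0 °C → rt (3 equiv of 15)
Reagents that add atoms: none
Why: Negishi cross-coupling at the C–I bond with retention of alkene geometry, the zinc reagent (one equivalent is spent on the hydroxyl) leaving the enal untouched, installs the 2-(silylmethyl)diene with C1 on the outside of its s-cis form.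

Step 7
Reactants: 16 (2E,5R,8Z)-9-(hydroxymethyl)-4,4,8-trimethyl-10-methylidene-5-(triethylsilyloxy)-11-(trimethylsilyl)undeca-2,8-dienal
Product: 17 (3R,5R,6S,10S)-11-hydroxy-3-(triethylsilyloxy)-12-(trimethylsilyl)drim-8-ene-6-carbaldehyde
Conditions: (2S,5S)-5-benzyl-2-tert-butyl-3-methylimidazolidin-4-one·CF3CO2H (20 mol%), MeCN/H2O (98:2), 0.02 M, −20 °C → rt
Reagents that add atoms: none
Why: Condensation of the enal with the imidazolidinone salt gives an (E)-iminium ion whose lowered LUMO is attacked by the tethered, allylsilane-activated diene in a concerted, asynchronous [4+2] cycloaddition (C5–C10 leading), and hydrolysis of the product iminium ion releases 17 and the amine; the closest known reaction type is the imidazolidinone-catalysed intramolecular Diels–Alder reaction of (E)-trienals. Ring B closes as the cyclohexene of the cycloaddition, both new bonds forming suprafacially on diene and dienophile, and ring A closes in the same event as the six-membered ring spanned by the C1–C4 tether in a chair, the C5–C10 bond lying exo to both π systems (fused, type 1 mode). C5 is controlled by the catalyst: the benzyl group covers one face of the iminium ion, so C10 should add to the open face of C5 and give 5R. C10 and the transient C6 centre follow from the endo transition state of the (E)-dienophile with the tether anti, which puts the inside methyl of the diene terminus trans to H5 (trans ring fusion, 10S) and the formyl group 6α; the alkene geometry fixed in step 4 holds C1 on the outside of the s-cis diene as this requires. The step needs facial selectivity (catalyst; the (R)-silyl ether at C3 is merely carried into the axial position and biases the chair only weakly), endo over exo selectivity (iminium ion under the diene, chair tether, Thorpe–Ingold effect of the C4 methyls) and fused over bridged closure (four-carbon tether, which also rules out attack of C7 on C5). The fully substituted diene terminus and the neopentyl β-carbon of the dienophile make this the step of highest risk.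

Step 8
Reactants: 17 (3R,5R,6S,10S)-11-hydroxy-3-(triethylsilyloxy)-12-(trimethylsilyl)drim-8-ene-6-carbaldehyde
Product: 18 (3R,5R,10S)-3-(triethylsilyloxy)-12-(trimethylsilyl)drim-8-en-11-ol
Conditions: RhCl(PPh3)3 (1.1 equiv), toluene, 110 °C
Reagents that add atoms: none
Why: Tsuji–Wilkinson decarbonylation (oxidative addition of rhodium into the formyl C–H bond, carbonyl extrusion, reductive elimination) replaces CHO by H, so C6 becomes the ring CH2 and ceases to be a stereocenter, while the tetrasubstituted allylsilane cannot insert.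

Step 9
Reactants: 18 (3R,5R,10S)-3-(triethylsilyloxy)-12-(trimethylsilyl)drim-8-en-11-ol
Product: 19 (3R,5R,9S,10S)-drim-8(12)-ene-3,11-diol
Conditions: TsOH·H2O (0.2 equiv), MeOH/CH2Cl2 (1:1), 0 °C → rt
Reagents that add atoms: none
Why: Protodesilylation of the allylsilane (SE2′): the proton should add to C9 on the α face, axially and anti to the axial C10 methyl, and loss of silicon from the β-silyl cation gives the exocyclic C8=C12 alkene with 9α-H and an equatorial CH2OH, while the same acid cleaves the triethylsilyl ether.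

Step 10
Reactants: 19 (3R,5R,9S,10S)-drim-8(12)-ene-3,11-diol
Product: 20 (3R,5R,8R,9S,10S)-drimane-3,8,11-triol
Conditions: Co(acac)2 (20 mol%), PhSiH3 (3 equiv), O2 (1 atm), THF, rt; aq. Na2S2O3
Reagents that add atoms: dioxygen, O=O
Why: Mukaiyama hydration (metal-hydride hydrogen-atom transfer): hydrogen is delivered to C12 and the tertiary C8 radical should capture O2 on the α face, away from the syn-axial C10 methyl, so that reduction of the peroxide in situ gives the equatorial 8α-hydroxyl and the axial 8β-methyl.

Step 11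
Reactants: 20 (3R,5R,8R,9S,10S)-drimane-3,8,11-triol; 21 7-hydroxy-2H-chromen-2-one
Product: 22 7-{[(3R,5R,8R,9S,10S)-3,8-dihydroxydriman-11-yl]oxy}-2H-chromen-2-one
Conditions: 21 (1.5 equiv), PPh3, DIAD, THF, 0 → 40 °C
Reagents that add atoms: none
Why: Mitsunobu etherification: only the primary C11 hydroxyl forms the oxyphosphonium ion and is displaced by the acidic phenol (SN2 at CH2, no stereocenter involved), the hindered axial C3 and tertiary C8 hydroxyls staying free.

Step 12
Reactants: 22 7-{[(3R,5R,8R,9S,10S)-3,8-dihydroxydriman-11-yl]oxy}-2H-chromen-2-one; 23 (Z)-2-methylbut-2-enoic acid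
Product: 25 (3R,5R,8R,9S,10S)-8-hydroxy-11-[(2-oxo-2H-chromen-7-yl)oxy]driman-3-yl (Z)-2-methylbut-2-enoate, via mixed anhydride 24 (not isolated)
Conditions: 23, 2,4,6-Cl3C6H2COCl, Et3N, toluene, rt; then 22, 80 °C
Reagents that add atoms: none
Why: Yamaguchi esterification through the mixed 2,4,6-trichlorobenzoic anhydride without a nucleophilic catalyst should acylate the hindered secondary 3α-hydroxyl while keeping the (Z)-geometry of the angelate; the tertiary 8-hydroxyl should not react, and C3 keeps its configuration because its C–O bond is not broken.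

Compound list
1 | pent-4-ynal | C#CCCC=O | starting material
2 | 3-methylbuta-1,2-diene | CC(C)=C=C | starting material
3 | B-(3-methylbut-2-en-1-yl)diisopinocampheylborane (not isolated) | CC(C)=CCB([C@@H]1C[C@@H]2C[C@H]([C@H]1C)C2(C)C)[C@@H]1C[C@@H]2C[C@H]([C@H]1C)C2(C)C | intermediate
4 | (4R)-3,3-dimethyloct-1-en-7-yn-4-yl diisopinocampheylborinate (not isolated) | C=CC(C)(C)[C@H](OB([C@@H]1C[C@@H]2C[C@H]([C@H]1C)C2(C)C)[C@@H]1C[C@@H]2C[C@H]([C@H]1C)C2(C)C)CCC#C | intermediate
5 | (4R)-3,3-dimethyloct-1-en-7-yn-4-ol | C=CC(C)(C)[C@H](O)CCC#C | intermediate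
6 | triethyl{[(4R)-3,3-dimethyloct-1-en-7-yn-4-yl]oxy}silane | C=CC(C)(C)[C@H](O[Si](CC)(CC)CC)CCC#C | intermediate
7 | lithium acetylide of 6 (not isolated) | [Li]C#CCC[C@@H](O[Si](CC)(CC)CC)C(C)(C)C=C | intermediate
8 | (6R)-7,7-dimethyl-6-(triethylsilyloxy)non-8-en-2-yn-1-ol | OCC#CCC[C@@H](O[Si](CC)(CC)CC)C(C)(C)C=C | intermediate
9 | alkenylmagnesium bromide (bromomagnesium alkoxide) from syn-methylmagnesiation of 8 (not isolated) | Br[Mg]OC/C([Mg]Br)=C(/C)CC[C@@H](O[Si](CC)(CC)CC)C(C)(C)C=C | intermediate
10 | (2E,6R)-2-iodo-3,7,7-trimethyl-6-(triethylsilyloxy)nona-2,8-dien-1-ol | OC/C(=C(/C)CC[C@@H](O[Si](CC)(CC)CC)C(C)(C)C=C)I | intermediate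
11 | (E)-but-2-enal (crotonaldehyde) | C/C=C/C=O | starting material
12 | (2E,5R,8E)-10-hydroxy-9-iodo-4,4,8-trimethyl-5-(triethylsilyloxy)deca-2,8-dienal | O=C/C=C/C(C)(C)[C@H](O[Si](CC)(CC)CC)CC/C(C)=C(/I)CO | intermediate
13 | (2-bromoprop-2-en-1-yl)trimethylsilane | C=C(Br)C[Si](C)(C)C | starting material
14 | [3-(trimethylsilyl)prop-1-en-2-yl]magnesium bromide (not isolated) | C=C([Mg]Br)C[Si](C)(C)C | intermediate
15 | [3-(trimethylsilyl)prop-1-en-2-yl]zinc chloride (not isolated) | C=C([Zn]Cl)C[Si](C)(C)C | intermediate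
16 | (2E,5R,8Z)-9-(hydroxymethyl)-4,4,8-trimethyl-10-methylidene-5-(triethylsilyloxy)-11-(trimethylsilyl)undeca-2,8-dienal | O=C/C=C/C(C)(C)[C@H](O[Si](CC)(CC)CC)CC/C(C)=C(/C(=C)C[Si](C)(C)C)CO | intermediate
17 | (3R,5R,6S,10S)-11-hydroxy-3-(triethylsilyloxy)-12-(trimethylsilyl)drim-8-ene-6-carbaldehyde (3α-OSiEt3, 5α-H, 6α-CHO, 10β-CH3) | CC[Si](CC)(CC)O[C@@H]1CC[C@]2(C)C(CO)=C(C[Si](C)(C)C)C[C@H](C=O)[C@H]2C1(C)C | intermediate
18 | (3R,5R,10S)-3-(triethylsilyloxy)-12-(trimethylsilyl)drim-8-en-11-ol | CC[Si](CC)(CC)O[C@@H]1CC[C@]2(C)C(CO)=C(C[Si](C)(C)C)CC[C@H]2C1(C)C | intermediate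
19 | (3R,5R,9S,10S)-drim-8(12)-ene-3,11-diol (3α-OH, 9α-H) | O[C@@H]1CC[C@]2(C)[C@@H](CO)C(=C)CC[C@H]2C1(C)C | intermediate
20 | (3R,5R,8R,9S,10S)-drimane-3,8,11-triol (3α-OH, 8α-OH) | O[C@@H]1CC[C@]2(C)[C@@H](CO)[C@](C)(O)CC[C@H]2C1(C)C | intermediate
21 | 7-hydroxy-2H-chromen-2-one (umbelliferone) | O=c1ccc2ccc(O)cc2o1 | starting material
22 | 7-{[(3R,5R,8R,9S,10S)-3,8-dihydroxydriman-11-yl]oxy}-2H-chromen-2-one | O[C@@H]1CC[C@]2(C)[C@@H](COc3ccc4ccc(=O)oc4c3)[C@](C)(O)CC[C@H]2C1(C)C | intermediate
23 | (Z)-2-methylbut-2-enoic acid (angelic acid) | C/C=C(/C)C(=O)O | starting material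
24 | (Z)-2-methylbut-2-enoic 2,4,6-trichlorobenzoic anhydride (not isolated) | C/C=C(/C)C(=O)OC(=O)c1c(Cl)cc(Cl)cc1Cl | intermediate
25 | (3R,5R,8R,9S,10S)-8-hydroxy-11-[(2-oxo-2H-chromen-7-yl)oxy]driman-3-yl (Z)-2-methylbut-2-enoate (CNP0189964.4) | C/C=C(/C)C(=O)O[C@@H]1CC[C@]2(C)[C@@H](COc3ccc4ccc(=O)oc4c3)[C@](C)(O)CC[C@H]2C1(C)C | target

Total step count: 12. Longest linear sequence: 12 steps (1 → 25).

Steps most likely to fail

Step 7 (iminium-catalysed cycloaddition). The process at risk is slow or unselective addition to the hindered iminium ion, with loss of facial control or competing exo closure. The fallback uses auxiliary control under Lewis acid activation and sets out from 10. Cross-metathesis of 10 with (S)-3-acryloyl-4-benzyloxazolidin-2-one (second-generation Hoveyda–Grubbs catalyst) would give the iodo (E)-enimide F1. Negishi coupling with 15 as in step 6 would give the triene imide F2. Me2AlCl (excess, CH2Cl2, −30 °C) would close both rings through the chelated s-cis imide, the diene adding endo on the face away from the benzyl group, to give the cycloadduct imide F3. LiOH/H2O2 would release the 6α-carboxylic acid F4. Its N-hydroxypyridine-2-thione ester F5 (DCC), irradiated with t-BuSH (Barton decarboxylation), would lose CO2 and return to the route at 18.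

Step 5 (cross-metathesis). The process at risk is failure of the neopentyl-type vinyl group to enter the metathesis cycle, or deactivation of the catalyst by the allylic alcohol. The fallback sets out from 10: oxidative cleavage of the vinyl group (OsO4 cat., NaIO4, 2,6-lutidine, dioxane/H2O; the tetrasubstituted iodoalkene is far less reactive) would give the α-quaternary aldehyde F6. Wittig olefination with (triphenylphosphoranylidene)acetaldehyde (toluene, 80 °C) would then return to the route at 12.

Step 10 (hydration). The process at risk is poor facial selectivity in the capture of O2 by the planar C8 radical. The fallback sets out from 19: epoxidation with mCPBA, expected on the α face for the same steric reason, would give the 8α,12-epoxide F7. Hydride opening at the primary carbon with LiAlH4 (THF, 0 °C → rt) would then return to the route at 20.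

Further compounds
F1 | step 7 | (S)-4-benzyl-3-[(2E,5R,8E)-10-hydroxy-9-iodo-4,4,8-trimethyl-5-(triethylsilyloxy)deca-2,8-dienoyl]oxazolidin-2-one | O=C(/C=C/C(C)(C)[C@H](O[Si](CC)(CC)CC)CC/C(C)=C(/I)CO)N1[C@@H](Cc2ccccc2)COC1=O
F2 | step 7 | (S)-4-benzyl-3-[(2E,5R,8Z)-9-(hydroxymethyl)-4,4,8-trimethyl-10-methylidene-5-(triethylsilyloxy)-11-(trimethylsilyl)undeca-2,8-dienoyl]oxazolidin-2-one | O=C(/C=C/C(C)(C)[C@H](O[Si](CC)(CC)CC)CC/C(C)=C(/C(=C)C[Si](C)(C)C)CO)N1[C@@H](Cc2ccccc2)COC1=O
F3 | step 7 | (S)-4-benzyl-3-{[11-hydroxy-3α-(triethylsilyloxy)-12-(trimethylsilyl)drim-8-en-6α-yl]carbonyl}oxazolidin-2-one | CC[Si](CC)(CC)O[C@@H]1CC[C@]2(C)C(CO)=C(C[Si](C)(C)C)C[C@H](C(=O)N3[C@@H](Cc4ccccc4)COC3=O)[C@H]2C1(C)C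
F4 | step 7 | 11-hydroxy-3α-(triethylsilyloxy)-12-(trimethylsilyl)drim-8-ene-6α-carboxylic acid | CC[Si](CC)(CC)O[C@@H]1CC[C@]2(C)C(CO)=C(C[Si](C)(C)C)C[C@H](C(=O)O)[C@H]2C1(C)C
F5 | step 7 | 2-thioxopyridin-1(2H)-yl 11-hydroxy-3α-(triethylsilyloxy)-12-(trimethylsilyl)drim-8-ene-6α-carboxylate | CC[Si](CC)(CC)O[C@@H]1CC[C@]2(C)C(CO)=C(C[Si](C)(C)C)C[C@H](C(=O)On3ccccc3=S)[C@H]2C1(C)C
F6 | step 5 | (3R,6E)-8-hydroxy-7-iodo-2,2,6-trimethyl-3-(triethylsilyloxy)oct-6-enal | O=CC(C)(C)[C@H](O[Si](CC)(CC)CC)CC/C(C)=C(/I)CO
F7 | step 10 | 8α,12-epoxydrimane-3α,11-diol | O[C@@H]1CC[C@]2(C)[C@@H](CO)[C@@]3(CO3)CC[C@H]2C1(C)C
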